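**Retrosynthetic overview**
1. The target is an (R)-2-alkyl-6-methyl-2,3-dihydro-4H-pyran-4-one with a C19 side chain (C1′ on ring C2, Z-alkene at C10′=C11′). The chain is cut at C5′–C6′, inside the saturated (CH2)9 tether, by a nickel-catalysed decarboxylative sp3–sp3 coupling: C5′ comes from a ring-bearing redox-active ester (radical after loss of CO2), C6′ from a bis(alkenyl)zinc.
2. Enabling feature: C5′ is separated from ring C2 by four CH2 groups, and the nearest π-bond (ring C5=C6) could only be reached through an eight-membered closure, so C5′ can be a free primary radical. C6′ is the terminus of a hex-5-enyl unit (C6′–C9′, then C10′=C11′), so it is kept closed-shell on zinc to exclude 5-exo cyclisation onto the Z-alkene.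
3. Ring formation: the only ring (O1–C2–C3–C4–C5–C6) is made first, by a BINOL–Ti-catalysed Mukaiyama aldol/cyclocondensation of methyl 7-oxoheptanoate with a 4-methoxy-2-silyloxypentadiene, which sets C2. The ester is then converted to the acid and the N-hydroxyphthalimide ester.
4. The Z-alkene comes from a salt-free Wittig reaction of nonylidenetriphenylphosphorane with the lactol of 5-hydroxypentanal, followed by alcohol → iodide → lithium → zinc.

Key step: step 7

Assumption: (S)-BINOL–Ti(IV) is taken to direct the nucleophile to the Si face of the aliphatic aldehyde, as in related BINOL–Ti allylations and Mukaiyama aldol reactions; if the sense proves opposite, (R)-BINOL is used.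

**Step 1**
Reactants: 1 (3E)-4-methoxypent-3-en-2-one
Product: 3 (3E)-4-methoxy-2-(trimethylsilyloxy)penta-1,3-diene, via lithium dienolate 2 (not isolated)
Conditions: LDA, THF, −78 °C; TMSCl, −78 °C → rt; non-aqueous work-up, distillation
Reagents that add atoms: chlorotrimethylsilane, C[Si](C)(C)Cl
Why: Kinetic deprotonation of the methyl ketone (α′-CH3) of the vinylogous ester and O-silylation of the cross-conjugated enolate (silyl enol ether formation) should give the 1-methoxy-3-silyloxy-type diene, with the (E)-enol ether geometry carried over from 1.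

**Step 2**
Reactants: 4 methyl 7-oxoheptanoate; 3 (3E)-4-methoxy-2-(trimethylsilyloxy)penta-1,3-diene
Product: 6 methyl 6-[(2R)-6-methyl-4-oxo-3,4-dihydro-2H-pyran-2-yl]hexanoate, via silyl aldol adduct 5 (not isolated)
Conditions: (S)-BINOL (20 mol %), Ti(Oi-Pr)4 (10 mol %), CF3CO2H (cat.), 4 Å MS, Et2O, −20 °C; then TFA, CH2Cl2, 0 °C
Reagents that add atoms: none
Why: In this catalytic asymmetric Mukaiyama aldol/cyclocondensation (formal hetero-Diels–Alder reaction) the chiral BINOL–Ti Lewis acid binds the aldehyde and directs the silyl enol ether terminus to its Si face, which sets C2 as (R), and TFA then closes the ring by 6-endo oxa-conjugate addition with loss of methanol while the remote methyl ester is a spectator.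

**Step 3**
Reactants: 6 methyl 6-[(2R)-6-methyl-4-oxo-3,4-dihydro-2H-pyran-2-yl]hexanoate
Product: 8 6-[(2R)-6-methyl-4-oxo-3,4-dihydro-2H-pyran-2-yl]hexanoic acid, via trimethylstannyl ester 7 (not isolated)
Conditions: Me3SnOH (4 equiv), ClCH2CH2Cl, 80 °C; then 5 % aq. HCl
Reagents that add atoms: trimethyltin hydroxide, C[Sn](C)(C)O
Why: Tin-mediated methyl ester hydrolysis runs under essentially neutral conditions, which should avoid the base-induced enolisation/β-elimination ring opening of the dihydropyranone that could erode C2, and the stannyl ester is protonated on acidic work-up.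

**Step 4**
Reactants: 8 6-[(2R)-6-methyl-4-oxo-3,4-dihydro-2H-pyran-2-yl]hexanoic acid
Product: 9 1,3-dioxoisoindolin-2-yl 6-[(2R)-6-methyl-4-oxo-3,4-dihydro-2H-pyran-2-yl]hexanoate
Conditions: N-hydroxyphthalimide, DIC, DMAP (10 mol %), CH2Cl2, rt
Reagents that add atoms: N-hydroxyphthalimide, ON1C(=O)c2ccccc2C1=O
Why: Carbodiimide (Steglich-type) esterification should convert the acid into the redox-active ester without affecting the vinylogous ester or C2.

**Step 5**
Reactants: 10 nonyl(triphenyl)phosphonium bromide; 11 tetrahydro-2H-pyran-2-ol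
Product: 13 (5Z)-tetradec-5-en-1-ol, via nonylidene ylide 12 (not isolated)
Conditions: 10 (2.2 equiv), NaHMDS (2.1 equiv), THF, 0 °C; then 11, −78 °C → rt
Reagents that add atoms: none
Why: Lithium-free Wittig olefination of the non-stabilised ylide with the open hydroxy-aldehyde form of the lactol proceeds through the kinetically favoured cis-oxaphosphetane and should therefore give mainly the (Z)-alkene, the extra equivalent of ylide serving to open the lactol as its alkoxide.

**Step 6**
Reactants: 13 (5Z)-tetradec-5-en-1-ol
Product: 14 (5Z)-1-iodotetradec-5-ene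
Conditions: PPh3, imidazole, I2, CH2Cl2, 0 °C → rt, dark
Reagents that add atoms: iodine, II
Why: Appel-type iodination converts the primary alcohol into the iodide by SN2 displacement of an alkoxyphosphonium ion, conditions under which the isolated (Z)-alkene should be untouched.

**Step 7**
Reactants: 14 (5Z)-1-iodotetradec-5-ene; 9 1,3-dioxoisoindolin-2-yl 6-[(2R)-6-methyl-4-oxo-3,4-dihydro-2H-pyran-2-yl]hexanoate
Product: 17 (2R)-6-methyl-2-[(10Z)-nonadec-10-en-1-yl]-2,3-dihydro-4H-pyran-4-one, via tetradecenyllithium 15 (not isolated), via dialkylzinc 16 (not isolated)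
Conditions: 14 (4.2 equiv), t-BuLi (8.4 equiv), Et2O/pentane, −78 °C; ZnCl2 (2.1 equiv), THF, −78 °C → rt; then 9 (1 equiv), NiCl2·glyme (20 mol %), 4,4′-di-tert-butyl-2,2′-bipyridine (40 mol %), THF/DMF, rt; aq. NH4Cl/HCl quench
Reagents that add atoms: none
Why: Transmetalation of 16 to a bipyridine–nickel(I) centre gives an alkyl–Ni(I) species that reduces the N-acyloxyphthalimide 9 by single-electron transfer; loss of CO2 and phthalimide anion releases the primary C5′ radical, which recombines with alkyl–Ni(II), and the dialkyl–Ni(III) reductively eliminates to form C5′–C6′. The closest known reaction type is the nickel-catalysed decarboxylative alkyl–alkyl Negishi coupling of redox-active esters with dialkylzinc reagents, established for primary–primary pairs. No ring is closed and no stereocentre is created; C2 lies four methylene groups from the radical centre and is not touched. The step needs chemoselective cross-coupling with the Z-alkene and the enone intact: the hex-5-enyl terminus C6′ never becomes a radical because it is carried on zinc, having been generated by iodine–lithium exchange at −78 °C (a closed-shell process for primary iodides) and transmetalated before warming, so 5-exo cyclisation onto C10′=C11′ is excluded. The radical sits on the ring side, where no π-bond can be reached through a ring smaller than eight, and the vinylogous ester is neither attacked by the dialkylzinc nor reduced at the potential at which the phthalimide ester accepts an electron.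

**Compound list**
1 | (3E)-4-methoxypent-3-en-2-one | CC(=O)/C=C(\C)OC | starting material
2 | lithium (3E)-4-methoxypenta-1,3-dien-2-olate | [Li+].[O-]C(=C)/C=C(\C)OC | intermediate
3 | (3E)-4-methoxy-2-(trimethylsilyloxy)penta-1,3-diene | C=C(O[Si](C)(C)C)/C=C(\C)OC | intermediate
4 | methyl 7-oxoheptanoate | COC(=O)CCCCCC=O | starting material
5 | methyl (7R,10E)-11-methoxy-9-oxo-7-(trimethylsilyloxy)dodec-10-enoate | COC(=O)CCCCC[C@H](CC(=O)/C=C(\C)OC)O[Si](C)(C)C | intermediate
6 | methyl 6-[(2R)-6-methyl-4-oxo-3,4-dihydro-2H-pyran-2-yl]hexanoate | COC(=O)CCCCC[C@@H]1CC(=O)C=C(C)O1 | intermediate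
7 | trimethylstannyl 6-[(2R)-6-methyl-4-oxo-3,4-dihydro-2H-pyran-2-yl]hexanoate | C[Sn](C)(C)OC(=O)CCCCC[C@@H]1CC(=O)C=C(C)O1 | intermediate
8 | 6-[(2R)-6-methyl-4-oxo-3,4-dihydro-2H-pyran-2-yl]hexanoic acid | OC(=O)CCCCC[C@@H]1CC(=O)C=C(C)O1 | intermediate
9 | 1,3-dioxoisoindolin-2-yl 6-[(2R)-6-methyl-4-oxo-3,4-dihydro-2H-pyran-2-yl]hexanoate | O=C(CCCCC[C@@H]1CC(=O)C=C(C)O1)ON1C(=O)c2ccccc2C1=O | intermediate
10 | nonyl(triphenyl)phosphonium bromide | CCCCCCCCC[P+](c1ccccc1)(c1ccccc1)c1ccccc1.[Br-] | starting material
11 | tetrahydro-2H-pyran-2-ol | OC1CCCCO1 | starting material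
12 | nonylidene(triphenyl)-λ5-phosphane | CCCCCCCCC=P(c1ccccc1)(c1ccccc1)c1ccccc1 | intermediate
13 | (5Z)-tetradec-5-en-1-ol | CCCCCCCC/C=C\CCCCO | intermediate
14 | (5Z)-1-iodotetradec-5-ene | CCCCCCCC/C=C\CCCCI | intermediate
15 | [(5Z)-tetradec-5-en-1-yl]lithium | CCCCCCCC/C=C\CCCC[Li] | intermediate
16 | bis[(5Z)-tetradec-5-en-1-yl]zinc | CCCCCCCC/C=C\CCCC[Zn]CCCC/C=C\CCCCCCCC | intermediate
17 | (2R)-6-methyl-2-[(10Z)-nonadec-10-en-1-yl]-2,3-dihydro-4H-pyran-4-one | CCCCCCCC/C=C\CCCCCCCCC[C@@H]1CC(=O)C=C(C)O1 | target

**Step count and risks**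
Total step count: 7. Longest linear sequence: 5 steps (steps 1, 2, 3, 4, 7); the second branch is 3 steps (5, 6, 7).

Steps most likely to fail:

Step 7. The C5′ radical may be reduced, dimerise or undergo β-hydride elimination faster than it is captured by alkyl–nickel, nickel hydrides may isomerise the Z-alkene, and the zinc reagent is consumed in fourfold excess. The fallback is a radical-free union of the same two carbons by hydroboration/B-alkyl Suzuki–Miyaura coupling; it sets out from diene 3 and phosphonium salt 10 and comes back at target 17. Commercial 6-bromohexan-1-ol is oxidised (TEMPO/PhI(OAc)2) to 6-bromohexanal F1. F1 and 3 under the conditions of step 2 should give, through the silyl aldol adduct (2E,6R)-11-bromo-2-methoxy-6-(trimethylsilyloxy)undec-2-en-4-one F2 (not isolated), (2R)-2-(5-bromopentyl)-6-methyl-2,3-dihydro-4H-pyran-4-one F3. Ylide 12, made from 10 as in step 5, and commercial pent-4-enal should give (5Z)-tetradeca-1,5-diene F4. Only the terminal alkene of F4 is hydroborated by 9-BBN (slight deficit, THF, rt), so that no B–H reaches the ketone, to give 9-[(5Z)-tetradec-5-en-1-yl]-9-borabicyclo[3.3.1]nonane F5. Without isolation F5 is coupled with F3 [Pd(OAc)2, PCy3, K3PO4·H2O, THF, rt] to give 17.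

Step 2. Facial discrimination by the BINOL–Ti catalyst may be insufficient with the methyl-substituted diene, or the diene may hydrolyse before it adds. The fallback replaces catalyst control by a covalent auxiliary with separable diastereomers; it sets out from aldehyde 4 and comes back at ester 6. The titanium enolate (TiCl4, i-Pr2NEt, CH2Cl2, −78 °C) of the N-acetyl derivative of (4R)-4-isopropyl-1,3-thiazolidine-2-thione adds to 4 in an acetate aldol reaction to give methyl (7R)-7-hydroxy-9-oxo-9-[(4R)-4-isopropyl-2-thioxo-1,3-thiazolidin-3-yl]nonanoate F6. The (4R)-auxiliary is taken to give the (7R)-adduct through the chelated transition state; the minor diastereomer is removed by chromatography, and the antipodal auxiliary is available if the sense is opposite. Aminolysis with MeNHOMe·HCl/imidazole gives methyl (7R)-7-hydroxy-9-[methoxy(methyl)amino]-9-oxononanoate F7. Excess 1-propynylmagnesium bromide (THF, −20 °C, slow toward the remote methyl ester) gives the β-hydroxy ynone methyl (7R)-7-hydroxy-9-oxododec-10-ynoate F8. Gold(I)- or silver(I)-catalysed 6-endo-dig oxa-cyclisation of F8 (CH2Cl2, rt) should then give 6.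

Step 5. Z-selectivity may erode through equilibration of the oxaphosphetane in the presence of the lactol alkoxide, and the E-isomer would be carried inseparably to the end. The fallback makes the alkene by alkyne semi-hydrogenation; it sets out from lactol 11 and comes back at alcohol 13. Homologation of 11 with the Ohira–Bestmann reagent (K2CO3, MeOH) gives hex-5-yn-1-ol F9 (also commercial). Its dianion (n-BuLi, 2.1 equiv, THF/DMPU) is alkylated with 1-bromooctane to give tetradec-5-yn-1-ol F10. Hydrogenation over Lindlar catalyst with quinoline should give 13 with the Z geometry fixed by syn addition.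

**Further compounds**
F1 | step 7 | 6-bromohexanal | O=CCCCCCBr
F2 | step 7 | (2E,6R)-11-bromo-2-methoxy-6-(trimethylsilyloxy)undec-2-en-4-one | BrCCCCC[C@H](CC(=O)/C=C(\C)OC)O[Si](C)(C)C
F3 | step 7 | (2R)-2-(5-bromopentyl)-6-methyl-2,3-dihydro-4H-pyran-4-one | BrCCCCC[C@@H]1CC(=O)C=C(C)O1
F4 | step 7 | (5Z)-tetradeca-1,5-diene | C=CCC/C=C\CCCCCCCC
F5 | step 7 | 9-[(5Z)-tetradec-5-en-1-yl]-9-borabicyclo[3.3.1]nonane | CCCCCCCC/C=C\CCCCB1C2CCCC1CCC2
F6 | step 2 | methyl (7R)-7-hydroxy-9-oxo-9-[(4R)-4-isopropyl-2-thioxo-1,3-thiazolidin-3-yl]nonanoate | COC(=O)CCCCC[C@@H](O)CC(=O)N1[C@H](C(C)C)CSC1=S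
F7 | step 2 | methyl (7R)-7-hydroxy-9-[methoxy(methyl)amino]-9-oxononanoate | COC(=O)CCCCC[C@@H](O)CC(=O)N(C)OC
F8 | step 2 | methyl (7R)-7-hydroxy-9-oxododec-10-ynoate | COC(=O)CCCCC[C@@H](O)CC(=O)C#CC
F9 | step 5 | hex-5-yn-1-ol | OCCCCC#C
F10 | step 5 | tetradec-5-yn-1-ol | CCCCCCCCC#CCCCCO
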